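A small charge of E, 1.00 mM against 0.050 M of X, stands in this flask, and the question is what it can do to the split of X between G and L.

| flask | X | E | remark | time |
|---|---|---|---|---|
| Saturday's | 0.050 M | 0.50 mM | run made earlier |  |
| Thursday's | 0.050 M | 0.75 mM | run made earlier |  |
| Monday's | 0.10 M | 1 mM | run made earlier |  |
| flask | 0.050 M | 1.00 mM |  | 8.0 min |

| run | time / min | G / % | L / % |
|---|---|---|---|
| Saturday's | 1.33 | 6.8 | 62.7 |
| Saturday's | 3.00 | 11.6 | 78.4 |
| Saturday's | 6.00 | 12.7 | 83.4 |
| Saturday's | 10.0 | 14.6 | 86.7 |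
| Thursday's | 1.33 | 6.0 | 59.0 |
| Thursday's | 3.00 | 12.3 | 77.9 |
| Thursday's | 6.00 | 13.3 | 85.6 |
| Thursday's | 10.0 | 12.3 | 85.1 |
| Monday's | 1.33 | 5.6 | 61.3 |
| Monday's | 3.00 | 12.4 | 76.7 |
| Monday's | 6.00 | 14.2 | 85.3 |
| Monday's | 10.0 | 13.9 | 86.2 |

(readings scatter by 1 percentage point)

- ratio of G to L at 2.0 s
- ratio of G to L at 8.0 min
- which of G and L there is more of at 8.0 min

- steps that have been proposed: X -> J; X <-> Z; X -> L; J -> G; J -> L; Z -> J; E + J -> Q

Among the proposed steps, J → G gives G, and E + J → Q takes J away. One E takes one J, so in this flask Q can reach 2.00 % of the X charged at the utmost: this is the ceiling, c(E) charged over c(X) charged. The second amount is G itself, read at 10.0 min as the mean of the three runs, 13.6 %, beside 86.0 % of L. The ceiling is smaller than that G, at 0.147 of it. Were the whole ceiling taken from that G, the ratio of G to L, read as 0.158, would sink to 0.135, and L would stay ahead. The reckoning here commits to that span for this flask at 8.0 min.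

The forecast gives one number from the same comparison: “E is only 1–2% of X, so it can remove at most about 2 points of G.” It expects 0.004 at 2.0 s, 0.147 at 8.0 min, and L ahead.

The flask gives 0.00460 at 2.0 s, above the forecast, and 0.158 at 8.0 min, with 13.5 % of G and 85.6 % of L, so L leads.

    X → J (k = 0.00417 /s)
    X ⇌ Z (K = 0.761, k = 0.00828 /s)
    X → L (k = 0.0166 /s)
    J → G (k = 0.0186 /s)
    J → L (k = 0.0168 /s)
    Z → J (k = 0.00284 /s)
    E + J → Q (k = 0.281 /M/s)

In this flask Q stands at 0.194 % at 8.00 min, which is 0.0970 of the ceiling. A neighbouring flask holds 0.0017 M of E, its other charges unchanged, so its ceiling is 3.40 % and the same reckoning puts its lowest ratio at 0.119. That flask reaches 0.328 % of Q at 8.00 min, 0.0965 of its ceiling, and its ratio of G to L is 0.157.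

The runs were computed from invented constants.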